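**Assumption:** of the two pseudoenantiomeric cinchona catalysts, the one that opens 1 to (R)-2 is used. The sense of induction is not asserted here and should be checked by the optical rotation of 2 before continuing.

## Structural features

1. The core is a cyclohex-3-ene ring, numbered here C1–C6: C1 carries the aroyl group, C2 the prenyl group, C3 the methyl group and the C3=C4 double bond, C5 is CH2, and C6 carries the phenyl group.
2. C6, C1 and C2 are three contiguous stereocentres, (1R,2S,6R): the aroyl group is trans to phenyl and cis to prenyl, so C2 and C6 are 1,3-trans across C1.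
3. C1 is α to the ketone and flanked by two stereocentres, so it is enolisable and must be kept away from base once set; C2 is allylic and next to the C3 methyl group.
4. The aroyl group is 2,4-dihydroxy-6-methoxyphenyl, an electron-rich arene that is unsymmetrical only through one O-methyl group, with one ortho OH hydrogen-bonded to the ketone.
5. The two trisubstituted alkenes (ring C3=C4 and prenyl) are sensitive to protic and Lewis acids.
6. The connectivity reads at once as a chalcone–ocimene [4+2] adduct.
7. The feature the key step exploits is the γ,δ-unsaturated carbonyl array O=C–C1–C2–C3=C4, in which C4 is tied back to C1 through C5 and C6. A retro-[3,3] shift across C1–C2 with a new C4–O bond turns the carbocycle into a six-membered lactone whose only stereocentres are C6 (phenyl) and C4 (carbinol), neither enolisable.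
8. The real difficulty is to set C1 and C2 relative to C6, with absolute control and unambiguous regiochemistry, without acid.

## Logic of the disconnections

**22 ⇒ 21 ⇒ 20.** Only an O–Si bond and one O–CH3 bond are changed. The unsymmetrical 2-OH/6-OMe arene is traced to a 2,6-dimethoxy-4-silyloxy arene whose two ortho positions are equivalent, so no regiochemical question arises when the arene is metalated or demethylated. The forward demand is that demethylation stops after one ortho methyl group and spares the alkenes and C1.

**20 ⇒ 14 + 16.** The aryl–C(=O) bond is cut. This separates the whole stereochemical problem (14) from a one-step arene (16). The forward acyl transfer must join two hindered partners without enolising C1.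

**14 ⇒ 12 ⇒ 11 (key).** The C1–C2 bond is cut and C4 is reconnected to the carboxyl oxygen (retro-Ireland–Claisen). The cyclohexene with three contiguous stereocentres becomes a δ-lactone with two 1,3-related, non-enolisable stereocentres and an (E)-trisubstituted alkene. The forward step must pass through the ring-enforced boat, so 11 must be the cis lactone with the E side chain. In one sentence, the route is the Ireland–Claisen ring contraction of 12 to 14, which does not describe a Diels–Alder route.

**11 ⇒ 10 ⇒ 9.** The lactone C–O(acyl) bond and the carbinol C–H bond are cut. The carbinol centre becomes a ketone reducible under reagent control, independent of the existing phenyl-bearing centre. The forward reduction must discriminate the alkenyl from the CH2 side of the ketone.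

**9 ⇒ 6 + 8 (from 7).** The C6=C7 double bond of 9 is cut. A stabilised acyl ylide guarantees the E geometry that later becomes the cis C1/C2 relationship. The forward olefination must be mild enough not to conjugate the β,γ-unsaturated aldehyde.

**6 ⇒ 2 + 3, and 2 ⇒ 1.** The C5–C6 bond of 6 is cut to an acid chloride and an ethylidene ylide. 2 is then traced to the meso anhydride 1, in which the future C6 centre is prochiral. The first stereocentre therefore costs one catalytic step on a commercial compound. The forward demand is high enantiotopic-group selectivity in the ring opening.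

## Other disconnections considered

**Alternative 1:** Cut C1–C2 and C5–C6 together. The forward step is an intermolecular Diels–Alder reaction of the chalcone A1 (cardamonin) with commercial (E)-β-ocimene, giving the target directly. This is the first route that comes to mind, and it is set aside for these reasons:
- The 1-alkyl and 2-methyl substituents of the diene push the larger HOMO coefficient towards opposite termini, so regiochemistry is not strongly biased.
- A1 is an electron-rich, cross-conjugated and therefore sluggish dienophile, and forcing conditions endanger the skipped triene.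
- Regio-, endo/exo and facial selectivity would all have to be delivered by one chiral Lewis acid in a single bimolecular event.
- The chosen plan makes the regiochemistry intramolecular and sets the absolute configuration in two separate reagent-controlled steps.

**Alternative 2:** Cut C3=C4. The forward step is ring-closing metathesis of the acyclic triene ketone A2 (isopropenyl and allyl termini). It is set aside for these reasons:
- The metathesis creates no stereocentre, so C6, C1 and C2 would have to be built on an open chain, with C1 α to a ketone between two stereocentres and each relationship needing its own control.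
- Closure forms a trisubstituted ring alkene from a 1,1-disubstituted partner, which is slow.
- The prenyl alkene offers the carbene a competing path (loss of isobutene and closure of a seven-membered ring from the allyl terminus).
- More steps would be needed for less stereochemical return than the sigmatropic plan, in which ring closure and two stereocentres come together.

**Alternative 3:** Cut C6–C(phenyl) and C1–H. The ynone A3 and ocimene would give the cyclohexa-1,4-dienyl ketone A4, and a Rh-catalysed asymmetric conjugate addition of phenylboronic acid to A4 followed by protonation at C1 would finish the ring. It is set aside for these reasons: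
- A4 is formed racemic at C2, so a chiral catalyst could at best resolve it.
- C2 in A4 is doubly allylic and vinylogously acidic, and the 1,4-diene is prone to conjugation and aromatisation.
- The regiochemical ambiguity of Alternative 1 returns in the cycloaddition.
- The C1 proton is delivered last with no secured control.
- The chosen plan sets C6 first, on a prochiral commercial anhydride, and relays it.

Key step: step 5

## Steps

Step 1
Reactants: 1 3-phenylglutaric anhydride (4-phenyloxane-2,6-dione)
Product: 2 (3R)-5-methoxy-5-oxo-3-phenylpentanoic acid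
Conditions: MeOH (10 equiv), cinchona-derived bifunctional thiourea catalyst (10 mol%, pseudoenantiomer giving R), MTBE, rt
Reagents that add atoms: methanol CO
Why: Organocatalytic desymmetrising alcoholysis of a meso anhydride: the quinuclidine nitrogen acts as general base for methanol while the hydrogen-bond donor activates one enantiotopic carbonyl. This sets the phenyl-bearing centre (C6 of the target) on a centre that is never enolisable later.

Step 2
Reactants: 2 (3R)-5-methoxy-5-oxo-3-phenylpentanoic acid; 3 ethyltriphenylphosphonium bromide
Product: 6 methyl (3R)-5-oxo-3-phenyl-6-(triphenyl-λ5-phosphanylidene)heptanoate, via acid chloride 4 (not isolated), via ethylidene ylide 5 (not isolated)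
Conditions: 2, (COCl)2, cat. DMF, CH2Cl2, 0 °C to rt, evaporate; 3 (2.1 equiv), n-BuLi (2.0 equiv), THF, 0 °C; then 4, −78 °C to rt
Reagents that add atoms: none
Why: C-acylation of a non-stabilised ylide by an acid chloride followed by transylidation with the second equivalent of ylide gives the stabilised acyl ylide. At −78 °C the acid chloride reacts far faster than the methyl ester, and the stereocentre is β to both carbonyls and so is untouched.

Step 3
Reactants: 6 methyl (3R)-5-oxo-3-phenyl-6-(triphenyl-λ5-phosphanylidene)heptanoate; 7 4-methylpent-3-en-1-ol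
Product: 9 methyl (3R,6E)-6,10-dimethyl-5-oxo-3-phenylundeca-6,9-dienoate, via 4-methylpent-3-enal 8 (not isolated)
Conditions: 7 (1.5 equiv), Dess–Martin periodinane, pyridine, CH2Cl2, 0 °C to rt, filter through Celite; then 6, CH2Cl2, 40 °C
Reagents that add atoms: none
Why: Buffered Dess–Martin oxidation followed by a Wittig reaction of the α-methyl acyl ylide. Stabilised ylides of this type give the (E)-trisubstituted enone under thermodynamic control of oxaphosphetane formation, and the near-neutral ylide should leave the β,γ-unsaturated aldehyde unconjugated.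

Step 4
Reactants: 9 methyl (3R,6E)-6,10-dimethyl-5-oxo-3-phenylundeca-6,9-dienoate
Product: 11 (4R,6R)-6-[(2E)-6-methylhepta-2,5-dien-2-yl]-4-phenyloxan-2-one, via hydroxy ester 10 (not isolated)
Conditions: (S)-Me-CBS (0.2 equiv), catecholborane (1.5 equiv), toluene, −78 °C; MeOH quench; then PPTS (cat.), toluene, 60 °C
Reagents that add atoms: none
Why: Corey–Bakshi–Shibata reduction with the α-methyl alkenyl group as the large substituent; the (S)-catalyst should deliver hydride to give the (5R)-allylic alcohol under reagent control, and catecholborane does not hydroborate the alkenes at −78 °C. Mild acid-catalysed lactonisation then gives the cis-4,6-disubstituted lactone; any trans lactone from residual (S)-2 or imperfect reduction is a diastereomer and can be removed here.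

Step 5
Reactants: 11 (4R,6R)-6-[(2E)-6-methylhepta-2,5-dien-2-yl]-4-phenyloxan-2-one
Product: 14 (1R,2S,6R)-3-methyl-2-(3-methylbut-2-en-1-yl)-6-phenylcyclohex-3-ene-1-carboxylic acid, via silyl ketene acetal 12 (not isolated), via silyl ester 13 (not isolated)
Conditions: LDA, THF, −78 °C; TBSCl, DMPU, −78 °C to rt; toluene, 110 °C; then THF–H2O–AcOH, rt
Reagents that add atoms: none
Why: Deprotonation at the only α-CH2 and O-silylation give the endocyclic silyl ketene acetal 12, whose O–C(allyl) bond and enol C=C lie in the same six-membered ring; a [3,3]-sigmatropic shift then forms C1–C2 as the C4–O bond breaks and gives silyl ester 13, hydrolysed to 14. The closest known reaction type is the Ireland–Claisen ring contraction of alkenyl lactone silyl ketene acetals to cycloalkene carboxylic acids. The cyclohexene ring C1–C6 is closed by a concerted suprafacial shift across the lactone through a boat (bicyclo[2.2.2]-like) transition state; a chair is geometrically impossible, so there is no chair/boat ambiguity. At C1, the side chain can only reach the face of the ketene acetal on which it is attached; since phenyl at C6 lies on that same face in the cis lactone, the carboxyl carbon ends trans to phenyl. At C2, the E geometry of the side-chain alkene places CH2-prenyl in the outside position of the boat, which maps to cis to the carboxyl group (the same relationship as in an endo cycloaddition). C6 is a spectator and keeps its R configuration, and the carbinol centre is consumed, its chirality being transferred to C1 and C2. The selectivities needed are O- over C-silylation (silyl chloride with DMPU at low temperature), cis lactone geometry (step 4) and E alkene geometry (step 3); regiochemistry cannot go wrong because the reacting termini are tethered.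

Step 6
Reactants: 15 3,5-dimethoxyphenol
Product: 16 (3,5-dimethoxyphenoxy)tri(propan-2-yl)silane
Conditions: TIPSCl, imidazole, DMF, rt
Reagents that add atoms: chlorotri(propan-2-yl)silane CC(C)[Si](Cl)(C(C)C)C(C)C
Why: Standard phenol silylation. The bulky, weakly directing TIPS ether shields its own ortho positions, so the later lithiation goes between the two methoxy groups.

Step 7
Reactants: 14 (1R,2S,6R)-3-methyl-2-(3-methylbut-2-en-1-yl)-6-phenylcyclohex-3-ene-1-carboxylic acid; 16 (3,5-dimethoxyphenoxy)tri(propan-2-yl)silane
Product: 20 {2,6-dimethoxy-4-[tri(propan-2-yl)silyloxy]phenyl}[(1R,2S,6R)-3-methyl-2-(3-methylbut-2-en-1-yl)-6-phenylcyclohex-3-en-1-yl]methanone, via acid chloride 17 (not isolated), via aryllithium 18 (not isolated), via arylcopper 19 (not isolated)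
Conditions: 14, (COCl)2, cat. DMF, CH2Cl2, 0 °C to rt, evaporate; 16, n-BuLi, THF, 0 °C to rt; CuBr·SMe2, −40 °C; then 17, −40 to 0 °C
Reagents that add atoms: none
Why: Directed ortho-lithiation between two methoxy groups, transmetalation to a weakly basic arylcopper and acylation by the acid chloride (organocopper ketone synthesis). The low basicity should avoid ketene formation and so preserve C1, and the di-ortho-substituted ketone resists a second addition.

Step 8
Reactants: 20 {2,6-dimethoxy-4-[tri(propan-2-yl)silyloxy]phenyl}[(1R,2S,6R)-3-methyl-2-(3-methylbut-2-en-1-yl)-6-phenylcyclohex-3-en-1-yl]methanone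
Product: 21 {2-hydroxy-6-methoxy-4-[tri(propan-2-yl)silyloxy]phenyl}[(1R,2S,6R)-3-methyl-2-(3-methylbut-2-en-1-yl)-6-phenylcyclohex-3-en-1-yl]methanone
Conditions: BCl3 (1.5 equiv), CH2Cl2, −78 to −20 °C; then H2O
Reagents that add atoms: none
Why: Chelation-assisted demethylation of an aryl methyl ether ortho to a ketone: boron bridges the carbonyl and one ortho oxygen and chloride removes that methyl group. The resulting boron chelate occupies the carbonyl, so the second, equivalent ortho methyl ether should survive; the two ortho positions being identical, only one product is possible.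

Step 9
Reactants: 21 {2-hydroxy-6-methoxy-4-[tri(propan-2-yl)silyloxy]phenyl}[(1R,2S,6R)-3-methyl-2-(3-methylbut-2-en-1-yl)-6-phenylcyclohex-3-en-1-yl]methanone
Product: 22 isopanduratin A, (2,4-dihydroxy-6-methoxyphenyl)[(1R,2S,6R)-3-methyl-2-(3-methylbut-2-en-1-yl)-6-phenylcyclohex-3-en-1-yl]methanone
Conditions: TBAF (1.1 equiv), AcOH (1.1 equiv), THF, 0 °C
Reagents that add atoms: none
Why: Fluoride cleavage of the aryl silyl ether. Buffering with acetic acid keeps the medium non-basic so that C1 is not enolised.

## Compound list

1 | 3-phenylglutaric anhydride (4-phenyloxane-2,6-dione) | O=C1CC(c2ccccc2)CC(=O)O1 | starting material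
2 | (3R)-5-methoxy-5-oxo-3-phenylpentanoic acid | COC(=O)C[C@@H](CC(=O)O)c1ccccc1 | intermediate
3 | ethyltriphenylphosphonium bromide | CC[P+](c1ccccc1)(c1ccccc1)c1ccccc1.[Br-] | starting material
4 | methyl (3S)-5-chloro-5-oxo-3-phenylpentanoate | COC(=O)C[C@@H](CC(Cl)=O)c1ccccc1 | intermediate
5 | ethylidene(triphenyl)-λ5-phosphane | CC=P(c1ccccc1)(c1ccccc1)c1ccccc1 | intermediate
6 | methyl (3R)-5-oxo-3-phenyl-6-(triphenyl-λ5-phosphanylidene)heptanoate | COC(=O)C[C@@H](CC(=O)C(C)=P(c1ccccc1)(c1ccccc1)c1ccccc1)c1ccccc1 | intermediate
7 | 4-methylpent-3-en-1-ol | CC(C)=CCCO | starting material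
8 | 4-methylpent-3-enal | CC(C)=CCC=O | intermediate
9 | methyl (3R,6E)-6,10-dimethyl-5-oxo-3-phenylundeca-6,9-dienoate | COC(=O)C[C@@H](CC(=O)/C(C)=C/CC=C(C)C)c1ccccc1 | intermediate
10 | methyl (3R,5R,6E)-5-hydroxy-6,10-dimethyl-3-phenylundeca-6,9-dienoate | COC(=O)C[C@@H](C[C@@H](O)/C(C)=C/CC=C(C)C)c1ccccc1 | intermediate
11 | (4R,6R)-6-[(2E)-6-methylhepta-2,5-dien-2-yl]-4-phenyloxan-2-one | O=C1C[C@H](c2ccccc2)C[C@@H](O1)/C(C)=C/CC=C(C)C | intermediate
12 | tert-butyl(dimethyl){[(2R,4R)-2-[(2E)-6-methylhepta-2,5-dien-2-yl]-4-phenyl-3,4-dihydro-2H-pyran-6-yl]oxy}silane | CC(C)(C)[Si](C)(C)OC1=C[C@H](c2ccccc2)C[C@@H](O1)/C(C)=C/CC=C(C)C | intermediate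
13 | tert-butyldimethylsilyl (1R,2S,6R)-3-methyl-2-(3-methylbut-2-en-1-yl)-6-phenylcyclohex-3-ene-1-carboxylate | CC(C)(C)[Si](C)(C)OC(=O)[C@@H]1[C@H](CC=C(C)C)C(C)=CC[C@H]1c1ccccc1 | intermediate
14 | (1R,2S,6R)-3-methyl-2-(3-methylbut-2-en-1-yl)-6-phenylcyclohex-3-ene-1-carboxylic acid | OC(=O)[C@@H]1[C@H](CC=C(C)C)C(C)=CC[C@H]1c1ccccc1 | intermediate
15 | 3,5-dimethoxyphenol | COc1cc(O)cc(OC)c1 | starting material
16 | (3,5-dimethoxyphenoxy)tri(propan-2-yl)silane | COc1cc(O[Si](C(C)C)(C(C)C)C(C)C)cc(OC)c1 | intermediate
17 | (1R,2S,6R)-3-methyl-2-(3-methylbut-2-en-1-yl)-6-phenylcyclohex-3-ene-1-carbonyl chloride | ClC(=O)[C@@H]1[C@H](CC=C(C)C)C(C)=CC[C@H]1c1ccccc1 | intermediate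
18 | {2,6-dimethoxy-4-[tri(propan-2-yl)silyloxy]phenyl}lithium | [Li]c1c(OC)cc(O[Si](C(C)C)(C(C)C)C(C)C)cc1OC | intermediate
19 | {2,6-dimethoxy-4-[tri(propan-2-yl)silyloxy]phenyl}copper(I) | [Cu]c1c(OC)cc(O[Si](C(C)C)(C(C)C)C(C)C)cc1OC | intermediate
20 | {2,6-dimethoxy-4-[tri(propan-2-yl)silyloxy]phenyl}[(1R,2S,6R)-3-methyl-2-(3-methylbut-2-en-1-yl)-6-phenylcyclohex-3-en-1-yl]methanone | COc1cc(O[Si](C(C)C)(C(C)C)C(C)C)cc(OC)c1C(=O)[C@@H]1[C@H](CC=C(C)C)C(C)=CC[C@H]1c1ccccc1 | intermediate
21 | {2-hydroxy-6-methoxy-4-[tri(propan-2-yl)silyloxy]phenyl}[(1R,2S,6R)-3-methyl-2-(3-methylbut-2-en-1-yl)-6-phenylcyclohex-3-en-1-yl]methanone | COc1cc(O[Si](C(C)C)(C(C)C)C(C)C)cc(O)c1C(=O)[C@@H]1[C@H](CC=C(C)C)C(C)=CC[C@H]1c1ccccc1 | intermediate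
22 | isopanduratin A, (2,4-dihydroxy-6-methoxyphenyl)[(1R,2S,6R)-3-methyl-2-(3-methylbut-2-en-1-yl)-6-phenylcyclohex-3-en-1-yl]methanone | COc1cc(O)cc(O)c1C(=O)[C@@H]1[C@H](CC=C(C)C)C(C)=CC[C@H]1c1ccccc1 | target

## Step count and least certain steps

Total step count: 9. Longest linear sequence: 8 steps (1 → 2 → 6 → 9 → 11 → 14 → 20 → 21 → 22); step 6 is a one-step branch.

**Step 5 (key step).** The sigmatropic shift may be slow relative to loss of the ketene acetal (hydrolysis back to 11, C-silylation). The enforced boat must bring a trisubstituted alkene terminus onto C1 while the alkenyl and phenyl groups both sit on the reacting face.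
Fallback, setting out from 11 and returning at 20 (steps 5 and 7 skipped): 11 is converted with KHMDS and diphenyl chlorophosphate into the ketene acetal phosphate F1. Pd-catalysed Negishi coupling with the arylzinc chloride F2 (from 18 and ZnCl2) gives the 6-aryl-3,4-dihydro-2H-pyran F3. F3 is a robust enol ether that can be held at 180–200 °C in o-dichlorobenzene until the oxa-Claisen shift through the same boat gives 20 directly. The point to watch there is retro-hetero-[4+2] cleavage, which would erode enantiopurity.

**Step 3.** The β,γ-unsaturated aldehyde may isomerise into conjugation before a sluggish olefination by the stabilised keto ylide, and the skipped dienone may drift into conjugation.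
Fallback, setting out from 4 and returning at 9: commercial 1-propynylmagnesium bromide and prenyl bromide (CuI catalysis) give the enyne 6-methylhept-5-en-2-yne F4. Syn-hydrozirconation with Cp2Zr(H)Cl, equilibrated to place zirconium on the methyl-bearing carbon, gives the alkenylzirconocene chloride F5. Copper-catalysed acylation of F5 with 4 gives 9 with retention of alkene geometry.

**Step 4.** Facial discrimination in the reduction may be insufficient because both ketone substituents are attached through carbon chains of similar size near the carbonyl.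
Fallback, setting out from 9 and returning at 11: Luche reduction gives 10 together with its C5 epimer, the (3R,5S)-hydroxy ester F6, and the two are separated. F6 is saponified to the (3R,5S)-hydroxy acid F7, and Mitsunobu lactonisation of F7 closes the ring with inversion at C5 to give the same cis lactone 11. The 10 obtained alongside is lactonised with retention as in step 4.

**Step 7.** Acyl transfer between two hindered partners may be slow, and competing ketene formation would epimerise C1.
Fallback, setting out from 14 and returning at 20: LiAlH4 reduction gives the primary alcohol F8 and Dess–Martin oxidation gives the aldehyde F9. Addition of 18 at −78 °C gives the diaryl-type carbinol F10 as a mixture at the new carbinol centre, and Dess–Martin oxidation of F10 gives 20.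

**Step 8.** Demethylation may run on to the second ortho ether, and the Lewis acid may trigger cationic reactions of the trisubstituted alkenes (hydrochlorination, Prins-type closure onto the activated ketone).
Fallback, setting out from 14 (through 17) and returning at 22: commercial 5-methoxyresorcinol is bis-silylated to the bis-TIPS ether F11. NBS bromination at the less hindered position between OMe and OTIPS gives the aryl bromide F12. Bromine–lithium exchange with t-BuLi at −78 °C gives the aryllithium F13, which is added to 17 at −78 °C to give the bis-silyl ketone F14. Buffered TBAF then gives 22 with no demethylation step.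

## Further compounds

F1 | step 5 | diphenyl (2R,4R)-2-[(2E)-6-methylhepta-2,5-dien-2-yl]-4-phenyl-3,4-dihydro-2H-pyran-6-yl phosphate | O=P(Oc1ccccc1)(Oc1ccccc1)OC1=C[C@H](c2ccccc2)C[C@@H](O1)/C(C)=C/CC=C(C)C
F2 | step 5 | chlorido{2,6-dimethoxy-4-[tri(propan-2-yl)silyloxy]phenyl}zinc | Cl[Zn]c1c(OC)cc(O[Si](C(C)C)(C(C)C)C(C)C)cc1OC
F3 | step 5 | {3,5-dimethoxy-4-[(2R,4R)-2-[(2E)-6-methylhepta-2,5-dien-2-yl]-4-phenyl-3,4-dihydro-2H-pyran-6-yl]phenoxy}tri(propan-2-yl)silane | COc1cc(O[Si](C(C)C)(C(C)C)C(C)C)cc(OC)c1C1=C[C@H](c2ccccc2)C[C@@H](O1)/C(C)=C/CC=C(C)C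
F4 | step 3 | 6-methylhept-5-en-2-yne | CC#CCC=C(C)C
F5 | step 3 | chloridobis(cyclopentadienyl)[(2E)-6-methylhepta-2,5-dien-2-yl]zirconium | C/C(=C\CC=C(C)C)[Zr+2]Cl.[CH-]1C=CC=C1.[CH-]1C=CC=C1
F6 | step 4 | methyl (3R,5S,6E)-5-hydroxy-6,10-dimethyl-3-phenylundeca-6,9-dienoate | COC(=O)C[C@@H](C[C@H](O)/C(C)=C/CC=C(C)C)c1ccccc1
F7 | step 4 | (3R,5S,6E)-5-hydroxy-6,10-dimethyl-3-phenylundeca-6,9-dienoic acid | OC(=O)C[C@@H](C[C@H](O)/C(C)=C/CC=C(C)C)c1ccccc1
F8 | step 7 | [(1R,2S,6R)-3-methyl-2-(3-methylbut-2-en-1-yl)-6-phenylcyclohex-3-en-1-yl]methanol | OC[C@@H]1[C@H](CC=C(C)C)C(C)=CC[C@H]1c1ccccc1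
F9 | step 7 | (1R,2S,6R)-3-methyl-2-(3-methylbut-2-en-1-yl)-6-phenylcyclohex-3-ene-1-carbaldehyde | O=C[C@@H]1[C@H](CC=C(C)C)C(C)=CC[C@H]1c1ccccc1
F10 | step 7 | {2,6-dimethoxy-4-[tri(propan-2-yl)silyloxy]phenyl}[(1R,2S,6R)-3-methyl-2-(3-methylbut-2-en-1-yl)-6-phenylcyclohex-3-en-1-yl]methanol (both carbinol epimers) | COc1cc(O[Si](C(C)C)(C(C)C)C(C)C)cc(OC)c1C(O)[C@@H]1[C@H](CC=C(C)C)C(C)=CC[C@H]1c1ccccc1
F11 | step 8 | [(5-methoxy-1,3-phenylene)bis(oxy)]bis[tri(propan-2-yl)silane] | COc1cc(O[Si](C(C)C)(C(C)C)C(C)C)cc(O[Si](C(C)C)(C(C)C)C(C)C)c1
F12 | step 8 | [(4-bromo-5-methoxy-1,3-phenylene)bis(oxy)]bis[tri(propan-2-yl)silane] | COc1cc(O[Si](C(C)C)(C(C)C)C(C)C)cc(O[Si](C(C)C)(C(C)C)C(C)C)c1Br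
F13 | step 8 | {2-methoxy-4,6-bis[tri(propan-2-yl)silyloxy]phenyl}lithium | COc1cc(O[Si](C(C)C)(C(C)C)C(C)C)cc(O[Si](C(C)C)(C(C)C)C(C)C)c1[Li]
F14 | step 8 | {2-methoxy-4,6-bis[tri(propan-2-yl)silyloxy]phenyl}[(1R,2S,6R)-3-methyl-2-(3-methylbut-2-en-1-yl)-6-phenylcyclohex-3-en-1-yl]methanone | COc1cc(O[Si](C(C)C)(C(C)C)C(C)C)cc(O[Si](C(C)C)(C(C)C)C(C)C)c1C(=O)[C@@H]1[C@H](CC=C(C)C)C(C)=CC[C@H]1c1ccccc1
A1 | alternative 1 | cardamonin, (E)-1-(2,4-dihydroxy-6-methoxyphenyl)-3-phenylprop-2-en-1-one | COc1cc(O)cc(O)c1C(=O)/C=C/c1ccccc1
A2 | alternative 2 | 1-{2,6-dimethoxy-4-[tri(propan-2-yl)silyloxy]phenyl}-6-methyl-2-(1-phenylbut-3-en-1-yl)-3-(prop-1-en-2-yl)hept-5-en-1-one, three stereocentres as in 22 | COc1cc(O[Si](C(C)C)(C(C)C)C(C)C)cc(OC)c1C(=O)[C@H]([C@H](CC=C(C)C)C(C)=C)[C@@H](CC=C)c1ccccc1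
A3 | alternative 3 | 1-{2,6-dimethoxy-4-[tri(propan-2-yl)silyloxy]phenyl}prop-2-yn-1-one | COc1cc(O[Si](C(C)C)(C(C)C)C(C)C)cc(OC)c1C(=O)C#C
A4 | alternative 3 | {2,6-dimethoxy-4-[tri(propan-2-yl)silyloxy]phenyl}[5-methyl-6-(3-methylbut-2-en-1-yl)cyclohexa-1,4-dien-1-yl]methanone (racemic) | COc1cc(O[Si](C(C)C)(C(C)C)C(C)C)cc(OC)c1C(=O)C1=CCC=C(C)C1CC=C(C)C
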